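**Retrosynthetic overview**

- The strategy rests on the three contiguous ring carbons of the benzene ring: C1 carries the ester carbonyl, C2 and C3 each carry OH. The C1 acyl carbon and the C2 oxygen are both taken from one heneicosyl carbonate unit; the C3 oxygen is carried as boron.
- Last disconnection: C3–OH back to C3–B(pinacolato), by oxidation of the C–B bond.
- Key disconnection: the C1–C(=O) and C2–O bonds, made together by insertion of a 3-borylbenzyne (C1≡C2, boron on C3) into the O–C(acyl) bond of the heneicosyl carbonate anion.
- Aryne precursor: a 2-boryl-6-silylphenyl triflate from 2,6-dibromophenol (O-silylation, retro-Brook shift, borylation, triflation); carbonate salt from heneicosan-1-ol, a base and CO2.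
- No ring is formed anywhere; the benzene ring is bought with 2,6-dibromophenol.

Key step: step 6

Remark on the chemistry: the alkyl carbonate is used as its isolated potassium salt made from the alkoxide and CO2, so that no hydrogencarbonate or free alcohol enters the aryne step as a proton donor. Fluoride is assumed to trigger at silicon faster than a boron-bound fluoride can expel triflate.

**Route**

Step 1
Reactants: 1 2,6-dibromophenol
Product: 2 (2,6-dibromophenoxy)trimethylsilane
Conditions: HMDS (0.7 equiv), THF, 70 °C; volatiles evaporated, crude used directly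
Reagents that add atoms: hexamethyldisilazane, C[Si](C)(C)N[Si](C)(C)C
Why: O-silylation of an acidic phenol by a silazane, driven by loss of ammonia.

Step 2
Reactants: 2 (2,6-dibromophenoxy)trimethylsilane
Product: 4 2-bromo-6-(trimethylsilyl)phenol, via aryllithium 3 (not isolated)
Conditions: n-BuLi (1.05 equiv), THF, −78 °C → rt; 1 M HCl (cold work-up)
Reagents that add atoms: none
Why: Bromine–lithium exchange at one of the two equivalent C–Br bonds, then a 1,3 O-to-C silyl shift (retro-Brook rearrangement) driven by formation of the lithium phenoxide; with one equivalent of n-BuLi the second bromine should remain.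

Step 3
Reactants: 4 2-bromo-6-(trimethylsilyl)phenol; 5 2-isopropoxy-4,4,5,5-tetramethyl-1,3,2-dioxaborolane
Product: 7 2-(4,4,5,5-tetramethyl-1,3,2-dioxaborolan-2-yl)-6-(trimethylsilyl)phenol, via dilithiated phenoxide 6 (not isolated)
Conditions: n-BuLi (2.2 equiv), THF, −78 → 0 °C; 5 (1.5 equiv), −78 °C → rt; 1 M HCl to pH 5
Reagents that add atoms: none
Why: Deprotonation of OH followed by bromine–lithium exchange gives the O,C-dilithio species, whose aryllithium is trapped by the borate ester (electrophilic borylation of an aryllithium); mild acid collapses the ate complex to the pinacol boronate.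

Step 4
Reactants: 7 2-(4,4,5,5-tetramethyl-1,3,2-dioxaborolan-2-yl)-6-(trimethylsilyl)phenol
Product: 8 2-(4,4,5,5-tetramethyl-1,3,2-dioxaborolan-2-yl)-6-(trimethylsilyl)phenyl trifluoromethanesulfonate
Conditions: Tf2O (1.2 equiv), pyridine (2 equiv), CH2Cl2, 0 °C → rt
Reagents that add atoms: trifluoromethanesulfonic anhydride, O=S(=O)(OS(=O)(=O)C(F)(F)F)C(F)(F)F
Why: O-sulfonylation of a phenol via the N-triflylpyridinium salt; aryl–SiMe3 and the pinacol boronate should tolerate these conditions, as ortho-silyl and ortho-boryl aryl triflates are made this way.

Step 5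
Reactants: 9 heneicosan-1-ol
Product: 11 potassium heneicosyl carbonate, via potassium heneicosan-1-olate 10 (not isolated)
Conditions: KH (1.0 equiv), THF, 40 °C; CO2 (1 atm), 0 °C → rt; evaporated, washed with dry pentane, stored under Ar
Reagents that add atoms: potassium hydride, [KH]; carbon dioxide, O=C=O
Why: Irreversible deprotonation of the alcohol and carboxylation of the alkoxide give the monoalkyl carbonate salt with dihydrogen as the only co-product, so the salt carries no proton source.

Step 6
Reactants: 8 2-(4,4,5,5-tetramethyl-1,3,2-dioxaborolan-2-yl)-6-(trimethylsilyl)phenyl trifluoromethanesulfonate; 11 potassium heneicosyl carbonate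
Product: 14 heneicosyl 2-hydroxy-3-(4,4,5,5-tetramethyl-1,3,2-dioxaborolan-2-yl)benzoate, via 3-borylbenzyne 12 (not isolated), via ortho-carbonate aryl anion 13 (not isolated)
Conditions: 11 (2 equiv), KF (3 equiv), 18-crown-6 (3 equiv), THF, 0 °C → rt, closed flask under Ar with ca. 0.1 atm CO2, slow addition of 8; 0.5 M HCl (work-up)
Reagents that add atoms: none
Why: Proposed new method: fluoride attacks silicon, triflate leaves and the aryne 12 forms between the former C–Si carbon (future C1) and the former C–OTf carbon (future C2); the anionic oxygen of 11 adds at C2, the C1 aryl anion 13 attacks the carbonate carbonyl through a four-membered transition state, and the tetrahedral intermediate expels the phenoxide in preference to the alkoxide, so the heneicosyloxycarbonyl group moves from oxygen to carbon and the C2–O and C1–C(=O) bonds are made in one operation. The closest known reactions are the insertion of arynes into carboxylic acids with O-to-C acyl shift to ortho-hydroxyaryl ketones, the anionic Fries shift of ortho-metallated aryl carbonates and carbamates, and three-component couplings of arynes with a nucleophile and CO2. No ring is closed and no stereocenter is formed. The step needs O-attack at C2 and not at C1: the electropositive boron on C3 donates through the sigma frame and distorts the aryne so that C2 is the more electrophilic end and the charge builds at the remote C1, a bias known for amine additions to 3-borylbenzynes and expected to grow when fluoride or the carbonate oxygen binds boron, whose empty p orbital can also deliver the oxygen to C2. It further needs triggering at silicon and not at boron, expected because ortho-boryl aryl triflates survive fluoride and carbonate bases, and it needs acyl transfer to outrun protonation or carboxylation of the aryl anion, hence the aprotic solvent, the proton-free salt and only a small CO2 pressure, just enough to hold back free alkoxide.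

Step 7
Reactants: 14 heneicosyl 2-hydroxy-3-(4,4,5,5-tetramethyl-1,3,2-dioxaborolan-2-yl)benzoate
Product: 15 heneicosyl 2,3-dihydroxybenzoate (the target)
Conditions: NaBO3·4H2O (3 equiv), THF/H2O (1:1), rt; 1 M HCl to pH 4, work-up under Ar
Reagents that add atoms: sodium perborate tetrahydrate (NaBO3·4H2O, dimeric anion), O[B-]1(O)OO[B-](O)(O)OO1.[Na+].[Na+]
Why: Ipso-oxidation of an arylboronic ester: hydroperoxide adds to boron, the aryl group shifts from boron to oxygen and the borate ester hydrolyses to the phenol; the weakly basic medium should spare the ester and limit oxidation of the catechol.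

**Compound list**

1 | 2,6-dibromophenol | Oc1c(Br)cccc1Br | starting material
2 | (2,6-dibromophenoxy)trimethylsilane | C[Si](C)(C)Oc1c(Br)cccc1Br | intermediate
3 | (2-bromo-6-lithiophenoxy)trimethylsilane | C[Si](C)(C)Oc1c([Li])cccc1Br | intermediate
4 | 2-bromo-6-(trimethylsilyl)phenol | C[Si](C)(C)c1cccc(Br)c1O | intermediate
5 | 2-isopropoxy-4,4,5,5-tetramethyl-1,3,2-dioxaborolane | CC(C)OB1OC(C)(C)C(C)(C)O1 | starting material
6 | lithium 2-lithio-6-(trimethylsilyl)phenoxide | C[Si](C)(C)c1cccc([Li])c1O[Li] | intermediate
7 | 2-(4,4,5,5-tetramethyl-1,3,2-dioxaborolan-2-yl)-6-(trimethylsilyl)phenol | C[Si](C)(C)c1cccc(B2OC(C)(C)C(C)(C)O2)c1O | intermediate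
8 | 2-(4,4,5,5-tetramethyl-1,3,2-dioxaborolan-2-yl)-6-(trimethylsilyl)phenyl trifluoromethanesulfonate | C[Si](C)(C)c1cccc(B2OC(C)(C)C(C)(C)O2)c1OS(=O)(=O)C(F)(F)F | intermediate
9 | heneicosan-1-ol | CCCCCCCCCCCCCCCCCCCCCO | starting material
10 | potassium heneicosan-1-olate | CCCCCCCCCCCCCCCCCCCCC[O-].[K+] | intermediate
11 | potassium heneicosyl carbonate | CCCCCCCCCCCCCCCCCCCCCOC(=O)[O-].[K+] | intermediate
12 | 3-(4,4,5,5-tetramethyl-1,3,2-dioxaborolan-2-yl)benzyne (1,2-didehydro, boron on the adjacent carbon) | C1#CC(B2OC(C)(C)C(C)(C)O2)=CC=C1 | intermediate
13 | potassium 2-[(heneicosyloxy)carbonyloxy]-3-(4,4,5,5-tetramethyl-1,3,2-dioxaborolan-2-yl)benzen-1-ide | CCCCCCCCCCCCCCCCCCCCCOC(=O)Oc1[c-]cccc1B1OC(C)(C)C(C)(C)O1.[K+] | intermediate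
14 | heneicosyl 2-hydroxy-3-(4,4,5,5-tetramethyl-1,3,2-dioxaborolan-2-yl)benzoate | CCCCCCCCCCCCCCCCCCCCCOC(=O)c1cccc(B2OC(C)(C)C(C)(C)O2)c1O | intermediate
15 | heneicosyl 2,3-dihydroxybenzoate | CCCCCCCCCCCCCCCCCCCCCOC(=O)c1cccc(O)c1O | target

**Step count**

Total steps: 7. Longest linear sequence: 6 (steps 1, 2, 3, 4, 6, 7); step 5 is the one-step side branch.

**Steps most likely to fail**

1. Step 6 (proposed new method). Several processes could take over:
   - protonation or carboxylation of the aryl anion before the acyl shift;
   - oxygen attack at the aryne carbon remote from boron;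
   - fluoride triggering at boron instead of silicon;
   - decarboxylation of the salt, followed by alkoxide addition to the aryne;
   - arylation of the product phenoxide by a second aryne.

   Fallback by known chemistry, setting out from heneicosan-1-ol 9 and coming back at the target 15: Appel bromination (CBr4, PPh3, CH2Cl2, 0 °C → rt) should give 1-bromoheneicosane F1. Alkylation of the carboxylate of commercial 2,3-dihydroxybenzoic acid with F1 (KHCO3, DMF, 60 °C) is selective for the carboxylate over the two phenols and should give 15 directly. Steps 1–4 and 7 are then not needed.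

2. Step 3. The second bromine–lithium exchange on an electron-rich lithium phenoxide may be incomplete, and the aryllithium may be alkylated by the 1-bromobutane formed or quenched by adventitious protons.

   Fallback setting out from 4 and coming back at 7: the phenol is capped as its benzyl ether (BnBr, K2CO3, DMF) to give [2-(benzyloxy)-3-bromophenyl]trimethylsilane F2. Clean exchange on the neutral ether (n-BuLi, THF, −78 °C) and trapping with 5 should give 2-[2-(benzyloxy)-3-(trimethylsilyl)phenyl]-4,4,5,5-tetramethyl-1,3,2-dioxaborolane F3. Hydrogenolysis (H2, Pd/C, EtOAc) then frees the phenol 7.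

3. Step 4. Sulfonylation of a phenol shielded on both sides may stall, or the electrophile and base may attack the boronate.

   Fallback setting out from 4 and coming back at 8: the order is reversed. The phenol 4 is triflated first (Tf2O, pyridine, CH2Cl2) to give 2-bromo-6-(trimethylsilyl)phenyl trifluoromethanesulfonate F4. Boron is then introduced by Miyaura borylation at the C–Br bond (B2pin2, Pd(dppf)Cl2, KOAc, dioxane, 80 °C) to give 8; the doubly ortho-substituted C–OTf bond is expected to be the slower site of oxidative addition.

**Further compounds**

F1 | step 6 | 1-bromoheneicosane | CCCCCCCCCCCCCCCCCCCCCBr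
F2 | step 3 | [2-(benzyloxy)-3-bromophenyl]trimethylsilane | C[Si](C)(C)c1cccc(Br)c1OCc1ccccc1
F3 | step 3 | 2-[2-(benzyloxy)-3-(trimethylsilyl)phenyl]-4,4,5,5-tetramethyl-1,3,2-dioxaborolane | C[Si](C)(C)c1cccc(B2OC(C)(C)C(C)(C)O2)c1OCc1ccccc1
F4 | step 4 | 2-bromo-6-(trimethylsilyl)phenyl trifluoromethanesulfonate | C[Si](C)(C)c1cccc(Br)c1OS(=O)(=O)C(F)(F)F
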